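The reagent in the reaction phase is the substrate's partner in the second step, and it reaches the substrate through the interface.

    reagent in the reaction phase ⇌ dormant form (K1 = 1.1, k1 = 0.41 min⁻¹)
    substrate + reagent in the reaction phase ⇌ product (K2 = 290 M⁻¹, k2 = 17 M⁻¹ min⁻¹)
    reagent in the reaction phase ⇌ reagent in the second phase, rate k3*([reagent in the reaction phase] - [reagent in the second phase]/K3) per volume of the first phase (K3 = 55, k3 = 0.067 min⁻¹)
    reagent in the reaction phase + product ⇌ idle adduct, settled at all times (K4 = 8.2 M⁻¹)

substrate 0.10 M; reagent in the second phase 0.700 equiv; time 80 min; volume of the second phase over the first 0.25

- product is meant together with its idle adduct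
- in the second phase: reagent in the second phase; everything else is in the first
- charges count per volume of the first phase; a concentration in a rate is the amount of a species over the volume of its own phase; every rate counts per litre of the first phase
- run time (flask): 80 min

- product and idle adduct together at 80 min, in percent of the substrate charged
- the change that raises the amount of product and idle adduct together at 80 min, in percent of the substrate charged most ("none" if none brings more than 2 percentage points) (elm / maple / none)
- amount of product and idle adduct together at 80 min, in percent of the substrate charged, after elm

Climb the ladder of time scales, from the fastest rung to the slowest.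

1. The forward rate of the second step, with substrate as charged, gives the reagent in the reaction phase a half-life of 0.41 min; the way back is not counted here.

2. The reagent in the reaction phase, R, and the dormant form relax together by the first step with a half-life of 0.886 min, shorter than the transfer half-life of the next rung, so you may take the dormant form as K times R, with K the constant of the first step.

3. Transfer has a half-life of 10.3 min. Because R is consumed faster than it is fed, R is quasi-steady and transfer is the rate-limiting step. Take feed equal to net reaction at each moment.

4. Over the run of 80 min, the stock drains and product pushes back. Let c be the second-phase concentration over the partition ratio. Its charged value gives a ceiling feed of 3.41 × 10⁻⁴ M min⁻¹.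

5. Replace the curve by its midpoint. Try a transferred amount T of 0.750 of the ceiling over the run, 0.0205 M, and put half of it into stock, substrate and product. Then c is 0.00435 M and R is 5.59 × 10⁻⁴ M. The mean feed, the transfer coefficient times c minus R, is 2.54 × 10⁻⁴ M min⁻¹. It returns T as 0.0203 M, so the trial holds.

6. Check the error. The feeds at the two ends are 3.28 × 10⁻⁴ M min⁻¹ and 1.75 × 10⁻⁴ M min⁻¹. Their average, 2.51 × 10⁻⁴ M min⁻¹, lies close to the mean feed, so the curve is nearly straight.

7. Subtract the free and dormant reagent held at the end, and I expect 18.2%.

8. The same reckoning transfers 0.0316 M after elm, which I put at 28.0%. It transfers 0.0399 M after maple, so I choose maple.

The forecast gave 18.1% (range 17% to 19.3%), 27.3% after elm (range 25.5% to 29%) and maple, holding that “Transfer therefore limits the rate”.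

The flask gives 18.2%, 27.2% after elm, and maple as the best change, with gains of 17 percentage points against 9.1 points for elm. At 80.0 min, 71.3% of the second-phase reagent's charge remains in this flask. Your mean feed, multiplied by the time and taken from the charge, leaves 71.0%.

Now take the neighbouring flask with 0.025 M of substrate, the equivalents and the time held. A trial of 0.600 of its ceiling gives a mean feed of 4.67 × 10⁻⁵ M min⁻¹, and after the held reagent is subtracted, 9.33%. The computed flask with that substrate gives 11.9%, more than this reckoning.

The constants were drawn at random within sensible limits.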